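**Retrosynthetic overview**

- The target is a meso dimer: two mirror-image cyclohexane rings (A and B) joined by a (Z,Z)-1,5-diene. Both rings are opened at once, each at the carbinol–quaternary bond C-1–C-2 (aldol) and at the ring CH2–CH2 bond C-5–C-6 (radical conjugate addition). This leads to an acyclic, symmetric C14 (4Z,8Z)-diformyl-dienedioic acid and two molecules of an isopropenyl ketone.
- Enabling feature: in each ring the quaternary carbon C-1 (CH3, acyl) is the α-carbon of the side-chain ketone. It lies between the ring CH2 C-6 (β-carbon of an α-methylene ketone) and the carbinol carbon C-2. Because C-2 sits on the alkylidene carbon C-3, it is the carbonyl carbon of a (Z)-enal. The distal CH2 C-5 is reached as a radical from a carboxylic acid that leaves as CO2.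
- The diacid-dialdehyde comes from succinaldehyde (the central CH2CH2 and both =CH carbons), two α-lithioacrolein acetal units and two orthoacetate units. A double Johnson orthoester Claisen rearrangement sets both trisubstituted alkenes and brings in the carboxyl carbons.
- The enone comes from 4-methylpent-3-enoic acid through its Weinreb amide and isopropenylmagnesium bromide.
- Ring order: no ring exists until the last step; rings A and B then form simultaneously.

Key step: step 7

Remark on the chemistry: the target is meso (ring A 1R,2S; ring B 1S,2R; both exocyclic alkenes Z), so no enantioselective step is needed. The route controls the cis relation of hydroxyl and acyl group within each ring and the alkene geometry, but the relation between the two rings only statistically.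

Remark on a reagent: the vinyl bromide of step 2 (2-bromoacrolein diethyl acetal) is taken as purchasable; otherwise it is made in one flask from acrolein diethyl acetal (Br2, then KOtBu).

Locants used in the text: in each ring C-1 is the quaternary carbon, C-2 the carbinol carbon, C-3 the alkylidene carbon, and C-4 to C-6 the CH2 groups.

**Route**

Step 1
Reactants: 1 2,5-dimethoxytetrahydrofuran
Product: 2 succinaldehyde
Conditions: H2O, 90 °C; distilled and used at once
Reagents that add atoms: water, O
Why: Acetal hydrolysis: hot water cleaves the cyclic bis(methyl acetal) to the free dialdehyde, which is used fresh because it oligomerizes; no stereocenter is formed.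

Step 2
Reactants: 2 succinaldehyde; 3 2-bromo-3,3-diethoxyprop-1-ene
Product: 5 1,1,8,8-tetraethoxy-2,7-dimethylideneoctane-3,6-diol (mixture of diastereomers), via vinyllithium 4 (not isolated)
Conditions: 3 (2.6 equiv), n-BuLi (2.5 equiv), THF, −78 °C; then 2 (1 equiv), −78 to −30 °C; H2O
Reagents that add atoms: n-butyllithium, [Li]CCCC (its lithium is carried in 4 only)
Why: Bromine–lithium exchange followed by twofold 1,2-addition of the alkenyllithium 4 to the dialdehyde (excess 4 at −78 °C should outrun enolization and loss of ethoxide); the two carbinol stereocenters form without control and both are erased in step 3.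

Step 3
Reactants: 5 1,1,8,8-tetraethoxy-2,7-dimethylideneoctane-3,6-diol; 6 triethyl orthoacetate
Product: 8 diethyl (4Z,8Z)-4,9-bis(diethoxymethyl)dodeca-4,8-dienedioate, via bis(ketene acetal) 7 (not isolated)
Conditions: 6 (10 equiv), EtCO2H (0.1 equiv), 138 °C, EtOH distilled off
Reagents that add atoms: none
Why: Two-directional Johnson orthoester Claisen rearrangement: each mixed ketene acetal of 7 rearranges through a chair transition state with the tether CH2 equatorial, which places it trans to the new CH2CH2CO2Et chain and cis to the acetal carbon in both trisubstituted alkenes (4Z,8Z), and installs the ester carbon that later leaves as CO2.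

Step 4
Reactants: 8 diethyl (4Z,8Z)-4,9-bis(diethoxymethyl)dodeca-4,8-dienedioate
Product: 10 (4Z,8Z)-4,9-diformyldodeca-4,8-dienedioic acid, via dilithium dicarboxylate 9 (not isolated)
Conditions: LiOH·H2O (4 equiv), THF/H2O 3:1, 0 to 20 °C; then 1 M HCl to pH 2, 0 °C, 1 h, light excluded; extraction, no chromatography, used at once
Reagents that add atoms: lithium hydroxide, [Li+].[OH-]; water, O
Why: Ester saponification with the aldehydes still masked, then mild acid hydrolysis of the α,β-unsaturated acetals (fast through the allyl-stabilized oxocarbenium ion) under cold, dark and short conditions chosen so that the less stable (Z)-enal does not isomerize; no stereocenter is formed and the alkene geometry of 8 is kept.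

Step 5
Reactants: 11 4-methylpent-3-enoic acid; 12 N,O-dimethylhydroxylamine hydrochloride
Product: 14 N-methoxy-N,4-dimethylpent-3-enamide, via acyl imidazole 13 (not isolated)
Conditions: CDI (1.1 equiv), CH2Cl2, 0 to 20 °C; then 12 (1.3 equiv), 20 °C
Reagents that add atoms: 1,1'-carbonyldiimidazole, O=C(n1ccnc1)n1ccnc1 (its imidazole ring is carried in 13 only)
Why: Amide coupling through the acyl imidazole 13 under neutral conditions that leave the β,γ-double bond in place.

Step 6
Reactants: 14 N-methoxy-N,4-dimethylpent-3-enamide; 15 isopropenylmagnesium bromide
Product: 17 2,6-dimethylhepta-1,5-dien-3-one, via magnesium chelate 16 (not isolated)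
Conditions: 15 (1.5 equiv), THF, −20 to 0 °C; inverse quench into cold 1 M HCl/Et2O; stored cold
Reagents that add atoms: none
Why: Weinreb ketone synthesis: the magnesium chelate 16 survives until work-up so that the Grignard reagent adds only once, and the inverse acidic quench protonates the released amine before it can add to the new vinyl ketone.

Step 7
Reactants: 10 (4Z,8Z)-4,9-diformyldodeca-4,8-dienedioic acid; 17 2,6-dimethylhepta-1,5-dien-3-one
Product: 19 target CNP0297042.2 (meso), via mono-annulated hydroxy ketone acid 18 (not isolated)
Conditions: 17 (6 equiv), Ir[dF(CF3)ppy]2(dtbbpy)PF6 (2 mol %), K2HPO4 (2.2 equiv), degassed DMF (0.02 M), 450 nm LEDs, 20 °C; pH 5 buffer work-up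
Reagents that add atoms: none
Why: Proposed new method: a two-directional decarboxylative radical–polar crossover (Giese/aldol) annulation; mechanistic reasoning: the photoexcited trivalent iridium complex oxidizes each carboxylate of 10, loss of CO2 leaves a primary alkyl radical that adds to the CH2 terminus of the isopropenyl ketone 17 (Giese addition), divalent iridium reduces the resulting tertiary α-keto radical to a potassium enolate, and this enolate adds to the neighbouring (Z)-enal carbonyl faster than it is protonated, so that the ring CH2–CH2 bond (C-5–C-6) and the carbinol–quaternary bond (C-1–C-2) are made in one operation at each end. The closest known reaction types are the photoredox decarboxylative Giese addition of primary carboxylic acids to enones and radical–polar crossover annulations in which the enolate left by a Giese addition closes by intramolecular aldol addition; untested is their combination with a carboxylate-derived primary radical and an enal acceptor, run twice on one substrate. Each cyclohexane ring closes by a 6-(enolexo)-exo-trig aldol addition that follows the intermolecular radical addition, a formal (4+2) annulation of the four-carbon unit C-2 to C-5 with the two-carbon unit C-6/C-1. Both stereocentres of a ring (C-1 and C-2) are set in the aldol step: allylic 1,3-strain with the tether CH2 that is cis to the aldehyde on the (Z)-alkene keeps the aldehyde hydrogen in the alkene plane and turns the forming C–O bond axial, and a potassium-bridged chair then places the oxyalkylidene (future acyl) group equatorial and gauche to that oxygen, which gives the hydroxyl cis to the acyl group and trans to the methyl group, the isomer that the O–H···O=C hydrogen bond should also favour if the aldol addition equilibrates. The step needs chemoselective radical addition (the 1,1-disubstituted enone terminus, used in excess, is a far better acceptor than the β-substituted enal or the trisubstituted prenyl alkene), 1,2- rather than 1,4-closure of the enolate (the competing 6-endo Michael closure would have to join the future quaternary carbon to a tertiary centre, and the phosphate buffer protonates the aldolate and stops retro-aldol leakage), a regiodefined enolate (it is formed only at C-1, so the acidic CH2 of the skipped enone is never deprotonated) and retention of the (Z)-enal geometry (weak base, short irradiation). The two ring closures are separated by the four-carbon tether and do not communicate, so 19 (meso) is expected together with its chiral, twofold-symmetric diastereomer in a statistical proportion; the two are diastereomers and are separated by chromatography (if needed on a chiral stationary phase), and the unwanted one can in principle be returned to the mixture by base-mediated retro-aldol/aldol equilibration.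

**Compound list**

1 | 2,5-dimethoxytetrahydrofuran | COC1CCC(OC)O1 | starting material
2 | succinaldehyde | O=CCCC=O | intermediate
3 | 2-bromo-3,3-diethoxyprop-1-ene | CCOC(OCC)C(Br)=C | starting material
4 | (3,3-diethoxyprop-1-en-2-yl)lithium | [Li]C(=C)C(OCC)OCC | intermediate
5 | 1,1,8,8-tetraethoxy-2,7-dimethylideneoctane-3,6-diol (mixture of diastereomers) | CCOC(OCC)C(=C)C(O)CCC(O)C(=C)C(OCC)OCC | intermediate
6 | triethyl orthoacetate | CC(OCC)(OCC)OCC | starting material
7 | 3,6-bis[(1-ethoxyethenyl)oxy]-1,1,8,8-tetraethoxy-2,7-dimethylideneoctane | C=C(OCC)OC(CCC(OC(=C)OCC)C(=C)C(OCC)OCC)C(=C)C(OCC)OCC | intermediate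
8 | diethyl (4Z,8Z)-4,9-bis(diethoxymethyl)dodeca-4,8-dienedioate | CCOC(=O)CC/C(=C/CC/C=C(/CCC(=O)OCC)C(OCC)OCC)C(OCC)OCC | intermediate
9 | dilithium (4Z,8Z)-4,9-bis(diethoxymethyl)dodeca-4,8-dienedioate | [Li+].[Li+].[O-]C(=O)CC/C(=C/CC/C=C(/CCC(=O)[O-])C(OCC)OCC)C(OCC)OCC | intermediate
10 | (4Z,8Z)-4,9-diformyldodeca-4,8-dienedioic acid | OC(=O)CC/C(=C/CC/C=C(/CCC(=O)O)C=O)C=O | intermediate
11 | 4-methylpent-3-enoic acid | CC(C)=CCC(=O)O | starting material
12 | N,O-dimethylhydroxylamine hydrochloride | CNOC.Cl | starting material
13 | 1-(1H-imidazol-1-yl)-4-methylpent-3-en-1-one | CC(C)=CCC(=O)n1ccnc1 | intermediate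
14 | N-methoxy-N,4-dimethylpent-3-enamide | CC(C)=CCC(=O)N(C)OC | intermediate
15 | isopropenylmagnesium bromide | CC(=C)[Mg]Br | starting material
16 | bromomagnesium 3-[methoxy(methyl)amino]-2,6-dimethylhepta-1,5-dien-3-olate | CC(C)=CCC(O[Mg]Br)(N(C)OC)C(C)=C | intermediate
17 | 2,6-dimethylhepta-1,5-dien-3-one | CC(C)=CCC(=O)C(C)=C | intermediate
18 | rac-(4Z)-4-formyl-8-[(1Z,2S,3R)-2-hydroxy-3-methyl-3-(4-methylpent-3-enoyl)cyclohexylidene]oct-4-enoic acid (relative configuration) | CC(C)=CCC(=O)[C@]1(C)CCC/C(=C/CC/C=C(/CCC(=O)O)C=O)[C@@H]1O | intermediate
19 | 1-[(1R,2S,3Z)-2-hydroxy-3-{4-[(1Z,2R,3S)-2-hydroxy-3-methyl-3-(4-methylpent-3-enoyl)cyclohexylidene]butylidene}-1-methylcyclohexyl]-4-methylpent-3-en-1-one (meso) | CC(C)=CCC(=O)[C@]1(C)CCC/C(=C/CC/C=C2/CCC[C@](C)(C(=O)CC=C(C)C)[C@@H]2O)[C@@H]1O | target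

**Step count and risks**

Total step count: 7. Longest linear sequence: 5 steps (steps 1, 2, 3, 4 and 7); the enone branch (steps 5 and 6) joins at step 7.

Steps most likely to fail:

1. Step 7 (proposed new method). The enolate may be protonated before it closes. The (Z)-enal may lose its geometry through sensitization by the photocatalyst or through γ-deprotonation. The enolate may close in the conjugate sense, or radicals may add to enals of other molecules. Fallback with known chemistry, setting out from 10 (with 17) and coming back at 19: the two events are run one after the other. The photoredox decarboxylative Giese addition is carried out under its established protic conditions (same iridium complex, K2HPO4, DMF with 10 equiv H2O), so that each enolate is protonated and the open-chain bis(keto aldehyde) (2Z,6Z)-2,7-bis(4,8-dimethyl-5-oxonon-7-en-1-yl)octa-2,6-dienedial F1 is isolated. A separate intramolecular aldol cyclization under mild reversible base (catalytic KOtBu, t-BuOH/THF, 0 °C) then closes both rings. Only the enolate at the methine carbon can reach the aldehyde through a six-membered transition state; the other enolate would need an eight-membered one. This gives 19 with the same statistical relation between the rings.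

2. Step 4. Acid-induced Z to E isomerization of the enal may occur during acetal cleavage or while the free diacid-dialdehyde is handled. Fallback, setting out from 2 and coming back at 10: the aldehyde carbon is carried at the alcohol level and oxidized under neutral conditions. 2-Bromo-3-[(4-methoxyphenyl)methoxy]prop-1-ene F2 (from 2,3-dibromopropene and 4-methoxybenzyl alcohol/NaH) is lithiated (n-BuLi, −78 °C) and added to 2 to give 2,7-bis{[(4-methoxyphenyl)methoxy]methyl}octa-1,7-diene-3,6-diol F3. Johnson orthoester Claisen rearrangement with 6 gives diethyl (4Z,8Z)-4,9-bis{[(4-methoxyphenyl)methoxy]methyl}dodeca-4,8-dienedioate F4. LiOH gives the diacid (4Z,8Z)-4,9-bis{[(4-methoxyphenyl)methoxy]methyl}dodeca-4,8-dienedioic acid F5. DDQ (CH2Cl2/pH 7 buffer) removes both ethers to give (4Z,8Z)-4,9-bis(hydroxymethyl)dodeca-4,8-dienedioic acid F6. MnO2 (CH2Cl2, 20 °C) oxidizes the two allylic alcohols without touching the alkene geometry and gives 10.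

3. Step 3. The chair preference may erode through 1,2-strain between the bulky diethoxymethyl group and the equatorial tether, and the 1,4-diol or the acetals may suffer acid-induced cyclodehydration or damage at 138 °C. Fallback, setting out from 5 and coming back at 9: the same bonds are made by an Ireland–Claisen rearrangement at or below room temperature. Acetylation (Ac2O, pyridine, DMAP) gives 1,1,8,8-tetraethoxy-2,7-dimethylideneoctane-3,6-diyl diacetate F7. LiN(iPr)2/Me3SiCl (THF, −78 °C) gives the bis(silyl ketene acetal) 1,1,8,8-tetraethoxy-2,7-dimethylidene-3,6-bis{[1-(trimethylsilyloxy)ethenyl]oxy}octane F8. On warming to 25 °C this rearranges through the same chair to bis(trimethylsilyl) (4Z,8Z)-4,9-bis(diethoxymethyl)dodeca-4,8-dienedioate F9. Aqueous LiOH cleaves the silyl esters and gives 9.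

**Further compounds**

F1 | step 7 | (2Z,6Z)-2,7-bis(4,8-dimethyl-5-oxonon-7-en-1-yl)octa-2,6-dienedial | CC(C)=CCC(=O)C(C)CCC/C(C=O)=C/CC/C=C(/CCCC(C)C(=O)CC=C(C)C)C=O
F2 | step 4 | 2-bromo-3-[(4-methoxyphenyl)methoxy]prop-1-ene | COc1ccc(COCC(Br)=C)cc1
F3 | step 4 | 2,7-bis{[(4-methoxyphenyl)methoxy]methyl}octa-1,7-diene-3,6-diol | COc1ccc(COCC(=C)C(O)CCC(O)C(=C)COCc2ccc(OC)cc2)cc1
F4 | step 4 | diethyl (4Z,8Z)-4,9-bis{[(4-methoxyphenyl)methoxy]methyl}dodeca-4,8-dienedioate | CCOC(=O)CC/C(=C/CC/C=C(/CCC(=O)OCC)COCc1ccc(OC)cc1)COCc1ccc(OC)cc1
F5 | step 4 | (4Z,8Z)-4,9-bis{[(4-methoxyphenyl)methoxy]methyl}dodeca-4,8-dienedioic acid | OC(=O)CC/C(=C/CC/C=C(/CCC(=O)O)COCc1ccc(OC)cc1)COCc1ccc(OC)cc1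
F6 | step 4 | (4Z,8Z)-4,9-bis(hydroxymethyl)dodeca-4,8-dienedioic acid | OC(=O)CC/C(=C/CC/C=C(/CCC(=O)O)CO)CO
F7 | step 3 | 1,1,8,8-tetraethoxy-2,7-dimethylideneoctane-3,6-diyl diacetate | CCOC(OCC)C(=C)C(OC(C)=O)CCC(OC(C)=O)C(=C)C(OCC)OCC
F8 | step 3 | 1,1,8,8-tetraethoxy-2,7-dimethylidene-3,6-bis{[1-(trimethylsilyloxy)ethenyl]oxy}octane | C=C(O[Si](C)(C)C)OC(CCC(OC(=C)O[Si](C)(C)C)C(=C)C(OCC)OCC)C(=C)C(OCC)OCC
F9 | step 3 | bis(trimethylsilyl) (4Z,8Z)-4,9-bis(diethoxymethyl)dodeca-4,8-dienedioate | C[Si](C)(C)OC(=O)CC/C(=C/CC/C=C(/CCC(=O)O[Si](C)(C)C)C(OCC)OCC)C(OCC)OCC
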